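Start at the early readings: the north run shows Q at 8.4% after 1.04 d and 8.4% after 12.0 d, a change inside the scatter of 0.5 percentage points, so expect a longer time, here 15 d, to add nothing to the flask. Turn cE next, at fixed 1.30 equiv of X: north at 0.50 M last reads 8.4% of Q and north-east at 2 M last reads 10.9%, and the flask's 1.0 M lies midway between them on a log scale. Turn X last: north-west, at the flask's 1 M of E but with 0.65 equiv of X, last reads 7.2% of Q, so expect the flask's charge of X, twice that, to lift Q above this reading.

Carry one rule through these turns: if Q and the loss of E both run at rates proportional to cE·cX, dividing one rate by the other cancels the course of X, and integrating leaves Q equal to a constant times the E used. The last readings give Q over E used as 0.312, 0.319 and 0.316; call their mean, 0.316, the selectivity s, the share of the E used that becomes Q. Take the flask's E used as the north and north-east midpoint, 30.5%, and my reckoning gives Q of 9.64%.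

| setting | north | north-east | north-west | flask |
|---|---|---|---|---|
| E | 0.50 M | 2 M | 1 M | 1.0 M |
| X | 1.3 equiv | 1.3 equiv | 0.65 equiv | 1.30 equiv |
| remark | run made earlier | run made earlier | run made earlier |  |
| time |  |  |  | 15 d |

- north (time / d: Q / %, E / %): 1.04: 8.4, 74.8; 1.67: 9.0, 74.5; 2.00: 8.8, 72.9; 3.00: 8.2, 72.7; 5.00: 8.4, 73.4; 8.00: 8.2, 72.6; 12.0: 8.4, 73.1
- north-east (time / d: Q / %, E / %): 0.625: 11.1, 66.3; 1.67: 10.9, 65.5; 3.00: 10.8, 65.8; 5.00: 11.8, 65.4; 8.00: 11.4, 64.3; 10.0: 10.8, 64.7; 12.0: 10.9, 65.8
- north-west (time / d: Q / %, E / %): 2.50: 7.5, 77.6; 5.00: 7.1, 78.0; 8.00: 7.2, 77.6; 10.0: 6.8, 77.6; 12.0: 7.2, 77.2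

(each reading ± 0.5 percentage points)

- the reaction counts as stopped when no species that holds the E changes by six tenths of a point or more over the second half of the time

* why nothing more happens at 15 d, or that something still does (all of E has reacted / it is still moving / X has run out first)
* amount of Q at 15 d, in percent of the E charged

The forecast answers X has run out first, on the ground that “X therefore seems to be lost unproductively”, and gives 9.6%, within 8.9% to 10.4%; my figure rests on the same runs.

The flask gives 10.1% of Q at 15 d, and the answer on its end is X has run out first, with X at 0% of its charge beside E at 68%, and Q still 10.1% at 150 d.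

    E + X → Q (k = 3.80 × 10⁻⁴ M⁻¹ min⁻¹)
    E + X → G (k = 7.92 × 10⁻⁴ M⁻¹ min⁻¹)
    E + X → Z (k = 2.41 × 10⁻⁵ M⁻¹ min⁻¹)
    X → L (k = 6.97 × 10⁻⁴ min⁻¹)
    2 X → J (k = 0.00249 M⁻¹ min⁻¹)

Put s to use: this flask's E used, 31.9%, times 0.316 gives 10.1% of Q. The neighbour flask at 0.60 M of E, with the same equivalents, ends with E at 72%, so s gives 8.97%, and that flask holds 9.03%.

The data stem from a simulated flask from invented constants.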